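## The problem

CNP0086724.3 (27) is a cis-fused hydroazulene: a cycloheptene (C1, C2, C3, C4, C8, C9, C10) shares the C4–C8 bond with a cyclopentane (C4, C5, C6, C7, C8). The numbering used throughout is: C1 the methyl-bearing alkene carbon, C2 the alkene CH, C3 the isovalerate carbinol, C4 the quaternary methyl carbon, C7 the isopropyl carbinol, C8 the ring-fusion CH, C9 the 4-hydroxybenzoate carbinol and C10 the remaining ring CH2. Five stereocentres must be set, four of them contiguous (C3, C4, C8, C9). O3 and O9 are cis to each other and to the cyclopentane bonds C4–C5 and C8–C7, the angular methyl and H8 lie on the opposite face, and at C7 the hydroxyl is on the face of H8 and the methyl while the isopropyl group points to the side of O9. If O3 and O9 are tied together they can dictate C4 and C8, and the cis ring fusion can then dictate C7, but only if oxygen rather than isopropyl is delivered from the open face; C3, next to the quaternary carbon, is the centre most at risk. No centre maps onto a chiral-pool compound, so the absolute configuration has to come from a reagent. The product carries a dehydration-prone tertiary alcohol, an allylic ester, a free phenol and two different esters on oxygens that are close in space, which excludes strong acid or base late and fixes the order of acylation; β-oxygenated ketones on the way are prone to β-elimination. The feature that invites the key step is the pair of cis oxygens on C3 and C9, 1,4 across the C4–C8 bond: joined as one bridging oxygen they define an 8-oxabicyclo[3.2.1]oct-6-ene with C4=C8 (methyl on C4) as the alkene and C2–C1–C10, oxidised at C1, as the three-carbon bridge, which is the retron of a furan–oxyallyl (4+3) cycloaddition.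

## Retrosynthesis

**Phenol and C3 ester.** The phenol is unmasked last, so 27 comes from its triisopropylsilyl ether 26. Cutting the C3–O acyl bond leads to allylic alcohol 24 and isovaleryl chloride 25. The C3–H bond is then cut, giving enone 23. Putting the aroyl group on O9 before the C3 oxygen exists avoids any need to tell two secondary hydroxyls apart. The forward reduction must deliver hydride to C3 on the face of the angular methyl.

**C1 methyl and the alkene.** Enone 23 is the oxidative-transposition product of tertiary allylic alcohol 22, so the C1=C2 alkene and the C3 carbonyl both derive from a C2=C3 alkene and a C1 carbinol. Ester 22 is cut at the C9–O acyl bond into triol 18 and acid 21 (one step from 4-hydroxybenzoic acid 19). Cutting the C1–CH3 bond of 18 gives hydroxy enone 17. This order keeps the ester away from the organometallic reagent and never passes through a β-acyloxy ketone.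

**The oxygen bridge.** Reconnecting O9 to C3 turns 17 into enol silane 16 and then bridged ketone 15, in which one oxygen holds C3 and C9. Forward, the C3–O bond must break and the C9–O bond must not, which means enolisation of the C1 ketone toward C2 and not toward C10. The two methylenes differ only through remote groups, so the choice is handed to a chiral lithium amide. On racemic 15 the base takes the C2 proton of one enantiomer and the C10 proton of the other. The material lost to the wrong direction of opening is therefore the unwanted enantiomer, and resolution costs no extra step.

**C7.** Ketone 15 comes from ketal 14. The C7–O bond of 14 is cut to alkene 13, the C7–isopropyl bond of 13 to enol triflate 12, and 12 to cyclopentanone 11. Direct addition of an isopropyl nucleophile to 11 was rejected: the open face of the C7 carbonyl is the face of H8, so the hydroxyl would end on the bridge side, the epimer of what is needed. Delivering oxygen, not carbon, to the open face gives the right centre.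

**The cyclopentane.** Cyclopentanone 11 is the one-carbon homologue of cyclobutanone 9 (C5–C6 and C6–C7 bonds). 9 comes from dichloride 8, and 8 from alkene 5 and dichloroketene 7 (from trichloroacetyl chloride 6) by cutting C4–C5 and C7–C8. A ketene [2+2] is preferred to a Pauson–Khand or a dipolar route because it places the carbonyl on the carbon attached to C8. Dechlorination before homologation is needed so that the unsubstituted C5 migrates and the ketone stays at C7.

**The seven-membered ring.** Ketal 5 is protected ketone 4, and 4 is cut at C2–C3 and C9–C10 into 3-methylfuran 1 and 2-methoxyallyl bromide 2. This removes the carbocycle and two stereocentres in one step and leaves two small achiral compounds. The forward reaction has only to close the ring; the symmetric allyl cation allows no regio- or endo/exo isomers.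

## Roads not taken

**Alternative 1:** The cut is the C4–C8 bond, with C4 reconnected to C9, so that the hydroazulene derives from the trans-decalin mesylate A1. Forward, the C9 alkoxide of A1 (KOtBu or Et2AlCl) pushes C4 from C9 to C8 anti to the equatorial mesylate; ring B contracts to the cyclopentane and ring A expands to the cycloheptanone A2. The shift is stereospecific, so C8 and the cis fusion are certain, C7 is already in place, and decalins of the Wieland–Miescher family are available enantiopure. On absolute configuration this road is clearly better than the chosen plan, which is racemic up to step 10. Its weak points are in A1 and after A2. In A1 the isopropyl group must be axial on ring B, 1,3-diaxial to the C9 oxygen, which is the arrangement an isopropyl nucleophile avoids. A2 has bare methylenes at C1 and C2 and carbonyl-level carbons at both C3 and C9, so two face-selective reductions, a differentiation of two ketones and the whole methyl-bearing alkene remain. Against the early enantiopurity the chosen plan sets a seven-membered ring that is made in one step with C9 oxygenated in its final configuration, and a C1 carbonyl that already sits where the methyl and alkene are built.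

**Alternative 2:** The cuts are C3–C4 and C1–C10. Forward, Rh2(R-DOSP)4 (divalent rhodium) converts diazo ester A3 into a vinylcarbenoid that cyclopropanates the terminal enol ether alkene of diene A4 (C1–C10 and C1–C9); the cis-divinylcyclopropane then rearranges (C3–C4 formed, C1–C9 broken) to cycloheptadiene A5. This is the shortest and most convergent way to the carbon skeleton, it is catalytic and enantioselective, and it makes the quaternary C4 in the ring-forming event; in step economy up to the bicycle it beats the chosen plan. The difficulties are these. The Cope step must form a quaternary centre at a tetrasubstituted alkene carbon through a boat transition state, and catalyst and chiral diene have to be matched. A5 has no oxygen at C3 or C7 and an ester where the C1 methyl belongs. As drawn, its isopropyl group is on the face of the angular methyl, so hydroxylation of C7–H with retention would give the C7 epimer. C8 would have to be set by protonation of the silyl enol ether. The chosen plan is longer, but each oxygen of 27 comes from a defined source (furan oxygen, ketene carbonyl, chromate) and no unactivated C–H bond needs oxidising.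

**Alternative 3:** The cuts are C7–C8 and C4–C5. Forward, SnCl4 ionises the dibenzyl ketal of carbinol A6 to a C7 oxocarbenium ion, alkene carbon C8 attacks it, and the C4 cation is quenched by shift of C5 from C3 to C4 as C3 becomes a ketone, giving hydroazulenone A7. One cascade builds the cyclopentane, the quaternary C4, the cis fusion and the fully substituted C7 with oxygen and isopropyl in place. For C7 this is better than the chosen plan, which spends steps 6 to 8 on that centre, and A7 arrives at the same C3 ketone stage as 23. The weak points are these. C9 emerges epimeric and must be inverted at a hindered carbinol. The C7 configuration depends on the oxocarbenium geometry and on the face of the alkene that is used, both steered only by the remote C9 silyl ether. A6 is a trisubstituted cycloheptene with three functionalised positions and is not obviously shorter to make than 11. Ring A of A7 still lacks the methyl and the alkene, and a tertiary benzyl ether must later be removed without touching that alkene. The chosen plan sets against this a C9 centre that is never at risk and a C1 carbonyl that gives the methyl and the alkene directly.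

Key step: step 1

Remark: compounds 3–15 are racemic and are drawn as the enantiomer that continues to 27; from 16 on the material belongs to a single enantiomeric series.
Remark: lithium (R,R)-bis(1-phenylethyl)amide is assumed to be the antipode that removes the axial C2 proton of the wanted enantiomer of 15; if the sense proves opposite, the (S,S)-amide is used and nothing else changes.

## Route

Step 1
Reactants: 1 3-methylfuran; 2 2-methoxyallyl bromide
Product: 4 rac-6-methyl-8-oxabicyclo[3.2.1]oct-6-en-3-one, via methyl enol ether 3 (not isolated)
Conditions: AgOCOCF3, Na2CO3, pentane, −78 °C → rt, dark; then HNO3 (dilute, aq.)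
Reagents that add atoms: water, O
Why: Silver trifluoroacetate (monovalent silver) abstracts bromide from 2 to give the 2-methoxyallyl cation, a three-carbon 2π component that adds across the two α-carbons of furan 1 and forms the C2–C3 and C9–C10 bonds. The closest known reaction type is the silver-promoted (4+3) cycloaddition of 2-alkoxyallyl halides with furans to 8-oxabicyclo[3.2.1]oct-6-en-3-ones. Whether concerted or stepwise, the seven-membered carbocycle closes when the enol ether terminus C10 bonds to the furan-derived oxocarbenium carbon C9 (a seven-membered closure, endo with respect to the enol ether), and the furan oxygen is left as the one-atom bridge. The new stereocentres C3 and C9 are the bridgeheads; their cis relationship is enforced by addition to one face of the planar furan, and no absolute control is exerted, so 4 is racemic. Proton loss from the bridged methoxycarbenium ion gives enol ether 3, which dilute acid hydrolyses to the C1 ketone. The selectivity needed is ring closure over simple electrophilic substitution or polymerisation of the furan; the electron-rich furan with both α-positions free, the non-nucleophilic counter-ion and the carbonate buffer favour closure. Because the allyl cation is symmetric and unsubstituted at its termini, no regio- or endo/exo isomers can form.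

Step 2
Reactants: 4 rac-6-methyl-8-oxabicyclo[3.2.1]oct-6-en-3-one
Product: 5 rac-ethylene ketal of 4 (6'-methylspiro[1,3-dioxolane-2,3'-[8]oxabicyclo[3.2.1]oct[6]ene])
Conditions: HOCH2CH2OH, PPTS, benzene, reflux (Dean–Stark)
Reagents that add atoms: ethylene glycol, OCCO
Why: Acid-catalysed ketalisation masks the C1 carbonyl, which would otherwise compete with the cyclobutanone, the C7 ketone and the C6 enolate made in steps 3–7. The dioxolane costs one step on and one off, against two each for reduction and silylation.

Step 3
Reactants: 5 rac-ethylene ketal of 4; 6 trichloroacetyl chloride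
Product: 8 rac-dichlorocyclobutanone ketal (exo-fused four-membered ring C4–C5–C7–C8; CCl2 = C5 on C4; C=O = C7 on C8; methyl and H8 endo), via dichloroketene 7 (not isolated)
Conditions: Zn–Cu couple, POCl3, Et2O, rt (slow addition of 6)
Reagents that add atoms: none
Why: Thermal [2+2] cycloaddition of dichloroketene to the strained, electron-rich trisubstituted alkene; the ketene approaches the exo face, syn to the oxygen bridge, so C4–C5 and C7–C8 form cis to O3 and O9 and the methyl and H8 become endo, which sets C4 and C8. The carbonyl carbon bonds to the less substituted C8 and CCl2 to C4, as with other trisubstituted alkenes; POCl3 binds ZnCl2 and spares the ketal.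

Step 4
Reactants: 8 rac-dichlorocyclobutanone ketal
Product: 9 rac-cyclobutanone ketal (C5 = CH2)
Conditions: Zn, NH4Cl, MeOH, rt
Reagents that add atoms: none
Why: Zinc reduction of the α,α-dichloroketone under buffered conditions that leave the ketal and the bridge alone; no stereocentre is touched. Removing chlorine first lets the CH2 group, not the ring-fusion carbon, migrate in step 5.

Step 5
Reactants: 9 rac-cyclobutanone ketal
Product: 11 rac-cyclopentanone ketal (exo-fused ring C4–C5–C6–C7(=O)–C8), via α-silyl ketone 10 (not isolated)
Conditions: Me3SiCHN2, AlMe3, CH2Cl2, −78 °C; then SiO2, moist CH2Cl2, rt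
Reagents that add atoms: (trimethylsilyl)diazomethane, C[Si](C)(C)C=[N+]=[N-]
Why: Lewis acid-promoted diazoalkane homologation (Tiffeneau–Demjanov type): the less substituted α-carbon C5 migrates in preference to the ring-fusion carbon C8, so the new carbon C6 enters between C5 and the carbonyl, which stays on C8 as the C7 ketone. Strain release lets the cyclobutanone react at −78 °C, and desilylation of 10 on silica avoids base, which could expel the C9 oxygen from a C8 enolate.

Step 6
Reactants: 11 rac-cyclopentanone ketal
Product: 12 rac-enol triflate (C6=C7–OSO2CF3)
Conditions: KN(SiMe3)2, THF, −78 °C; PhNTf2, −78 → 0 °C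
Reagents that add atoms: N-phenylbis(trifluoromethanesulfonimide), O=S(=O)(N(c1ccccc1)S(=O)(=O)C(F)(F)F)C(F)(F)F
Why: Kinetic deprotonation at the unhindered C6 methylene, not at the endo ring-fusion hydrogen on C8, followed by O-triflation gives the C6=C7 enol triflate. Keeping the enolate away from C8 also prevents β-elimination of the C9–O bond.

Step 7
Reactants: 12 rac-enol triflate
Product: 13 rac-7-isopropyl alkene (C6=C7)
Conditions: iPrMgCl, Fe(acac)3 (cat.), THF/NMP, −30 °C
Reagents that add atoms: isopropylmagnesium chloride, CC(C)[Mg]Cl
Why: Iron-catalysed Kumada-type cross-coupling of an alkenyl triflate with a secondary alkyl Grignard reagent puts the isopropyl group on C7 without creating a stereocentre. This avoids carbonyl addition to 11, which would place isopropyl on the open face and give the wrong C7 epimer.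

Step 8
Reactants: 13 rac-7-isopropyl alkene
Product: 14 rac-tertiary alcohol (C7 hydroxyl on the face of H8 and the C4 methyl; isopropyl toward the oxygen bridge)
Conditions: Co(acac)2 (cat.), PhSiH3, O2 (1 atm), THF/iPrOH, rt
Reagents that add atoms: dioxygen, O=O
Why: Mukaiyama hydration: hydrogen-atom transfer to C6 gives the tertiary C7 radical, which is trapped by O2 on the outer face of the cyclopentane, away from C9, C3 and the oxygen bridge that lean over the inner face. The hydroxyl therefore ends cis to H8 and the angular methyl, the C7 configuration of 27.

Step 9
Reactants: 14 rac-tertiary alcohol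
Product: 15 rac-hydroxy ketone (C1 ketone; oxygen bridge C3–C9; C7 carbinol)
Conditions: HCl (1 M, aq.), acetone, rt
Reagents that add atoms: water, O
Why: Mild acid hydrolysis of the dioxolane; the tertiary alcohol and the bridging ether tolerate dilute acid at room temperature.

Step 10
Reactants: 15 rac-hydroxy ketone
Product: 16 bis(trimethylsilyl) compound (C1=C2 trimethylsilyl enol ether; C7 trimethylsilyl ether; single enantiomeric series)
Conditions: Me3SiCl (excess), THF, −100 °C; LiN[(R)-CH(CH3)Ph]2·LiCl (2.4 equiv); Et3N, pentane, filtration
Reagents that add atoms: chlorotrimethylsilane, C[Si](C)(C)Cl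
Why: Enantiotopic-group-selective deprotonation of an 8-oxabicyclo[3.2.1]octan-3-one by a chiral lithium amide with in situ silylation (Simpkins-type). The base reads the local chirality of the bridged ketone, so it takes the axial C2 proton in the wanted enantiomer and the axial C10 proton in the mirror image, a regiodivergent resolution. The C7 alkoxide is silylated in the same flask.

Step 11
Reactants: 16 bis(trimethylsilyl) compound
Product: 17 hydroxy enone (cis-fused hydroazulene; C1 ketone; C2=C3; C9 and C7 hydroxyls)
Conditions: Me3SiOTf (cat.), CH2Cl2, −78 → −40 °C; then citric acid, MeOH, 0 °C; chromatography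
Reagents that add atoms: none
Why: Silyl triflate-catalysed ring opening: silylation of the bridging oxygen and push from the enol silane cleave the C3–O bond only, leaving O9 on C9 with its configuration; acidic methanolysis then removes both silyl groups. The material from the mirror-image half has cleaved C9–O instead and is a constitutional isomer, so chromatography here secures regiochemistry and absolute configuration together.

Step 12
Reactants: 17 hydroxy enone
Product: 18 triol (C1 tertiary allylic carbinol bearing the new methyl; C2=C3)
Conditions: MeLi, CeCl3, THF, −78 °C; NH4Cl (aq.)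
Reagents that add atoms: methyllithium, [Li]C
Why: 1,2-Addition of the weakly basic organocerium reagent to the enone carbonyl, with the two hydroxyls carried as alkoxides. The configuration of the new C1 carbinol does not matter because C1 becomes trigonal in step 15.

Step 13
Reactants: 19 4-hydroxybenzoic acid
Product: 21 4-(triisopropylsilyloxy)benzoic acid, via silyl ester 20 (not isolated)
Conditions: iPr3SiCl, imidazole, DMF, rt; then AcOH, THF/H2O, rt
Reagents that add atoms: chlorotriisopropylsilane, CC(C)[Si](Cl)(C(C)C)C(C)C
Why: Bis-silylation followed by selective hydrolysis of the labile silyl ester leaves the aryl silyl ether, a phenol mask that survives steps 14–17 and is removed by fluoride without touching esters.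

Step 14
Reactants: 18 triol; 21 4-(triisopropylsilyloxy)benzoic acid
Product: 22 C9 4-(triisopropylsilyloxy)benzoate of 18
Conditions: EDC·HCl, DMAP, CH2Cl2, rt
Reagents that add atoms: none
Why: Steglich esterification; only the secondary C9 hydroxyl reacts, the tertiary C1 and C7 hydroxyls being inert under carbodiimide/DMAP conditions. C9 keeps the configuration fixed by the former oxygen bridge.

Step 15
Reactants: 22 C9 4-(triisopropylsilyloxy)benzoate of 18
Product: 23 transposed enone (C3 ketone; C1(CH3)=C2)
Conditions: pyridinium chlorochromate, NaOAc, 4 Å molecular sieves, CH2Cl2, rt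
Reagents that add atoms: pyridinium chlorochromate, [O-][Cr](=O)(=O)Cl.c1cc[nH+]cc1
Why: Babler–Dauben oxidative transposition: the tertiary allylic chromate ester shifts [3,3] to C3 and is oxidised there, giving the C3 ketone and the trisubstituted C1=C2 alkene of 27. The saturated tertiary C7 alcohol and the aryl ester are inert to buffered chlorochromate.

Step 16
Reactants: 23 transposed enone
Product: 24 allylic alcohol (C3 hydroxyl cis to O9 and trans to the angular methyl)
Conditions: NaBH4, CeCl3·7H2O, MeOH, −78 °C
Reagents that add atoms: none
Why: Luche 1,2-reduction. In the favoured half-chair of the cycloheptenone (C8 and C9 above the enone plane, the C9 ester and C7 equatorial) the angular methyl is pseudo-equatorial and the cyclopentane carbon C5 is pseudo-axial on the lower face. The small hydride should therefore add from the upper face, cis to the methyl, placing the C3 hydroxyl cis to O9 and to the cyclopentane.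

Step 17
Reactants: 24 allylic alcohol; 25 isovaleryl chloride
Product: 26 O-triisopropylsilyl ether of 27
Conditions: pyridine, DMAP (cat.), CH2Cl2, 0 °C
Reagents that add atoms: none
Why: DMAP-catalysed acylation of the secondary allylic C3 hydroxyl; the hindered tertiary C7 hydroxyl does not compete at 0 °C.

Step 18
Reactants: 26 O-triisopropylsilyl ether of 27
Product: 27 CNP0086724.3
Conditions: Bu4NF, AcOH, THF, 0 °C
Reagents that add atoms: none
Why: Fluoride cleavage of the aryl silyl ether, buffered with acetic acid so that the phenoxide cannot promote acyl migration or ester cleavage.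

## Compound list

1 | 3-methylfuran | Cc1ccoc1 | starting material
2 | 2-methoxyallyl bromide (3-bromo-2-methoxyprop-1-ene) | COC(=C)CBr | starting material
3 | rac-3-methoxy-7-methyl-8-oxabicyclo[3.2.1]octa-2,6-diene (methyl enol ether of 4; forms with its double-bond isomer, both give 4) | COC1=C[C@H]2C(C)=C[C@H](O2)C1 | intermediate (not isolated)
4 | rac-6-methyl-8-oxabicyclo[3.2.1]oct-6-en-3-one | O=C1C[C@H]2C(C)=C[C@H](O2)C1 | intermediate
5 | rac-6'-methylspiro[1,3-dioxolane-2,3'-[8]oxabicyclo[3.2.1]oct[6]ene] | C1COC2(O1)C[C@H]3C(C)=C[C@H](O3)C2 | intermediate
6 | trichloroacetyl chloride | ClC(=O)C(Cl)(Cl)Cl | starting material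
7 | dichloroketene | ClC(Cl)=C=O | intermediate (not isolated)
8 | rac-dichlorocyclobutanone ketal (exo [2+2] adduct of 5; CCl2 on C4, C=O on C8) | C1COC2(O1)C[C@H]3[C@]4(C)C(Cl)(Cl)C(=O)[C@@H]4[C@H](O3)C2 | intermediate
9 | rac-cyclobutanone ketal | C1COC2(O1)C[C@H]3[C@]4(C)CC(=O)[C@@H]4[C@H](O3)C2 | intermediate
10 | rac-α-trimethylsilyl cyclopentanone ketal (silicon on C6, either epimer) | C1COC2(O1)C[C@H]3[C@]4(C)CC([Si](C)(C)C)C(=O)[C@@H]4[C@H](O3)C2 | intermediate (not isolated)
11 | rac-cyclopentanone ketal (C7 ketone) | C1COC2(O1)C[C@H]3[C@]4(C)CCC(=O)[C@@H]4[C@H](O3)C2 | intermediate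
12 | rac-enol triflate (C6=C7–OTf) | C1COC2(O1)C[C@H]3[C@]4(C)CC=C(OS(=O)(=O)C(F)(F)F)[C@@H]4[C@H](O3)C2 | intermediate
13 | rac-7-isopropyl alkene (C6=C7) | C1COC2(O1)C[C@H]3[C@]4(C)CC=C(C(C)C)[C@@H]4[C@H](O3)C2 | intermediate
14 | rac-tertiary alcohol ketal (C7 OH cis to H8 and the C4 methyl) | C1COC2(O1)C[C@H]3[C@]4(C)CC[C@](O)(C(C)C)[C@@H]4[C@H](O3)C2 | intermediate
15 | rac-hydroxy ketone (C1 ketone, C3–O–C9 bridge, C7 carbinol) | O=C1C[C@H]3[C@]4(C)CC[C@](O)(C(C)C)[C@@H]4[C@H](O3)C1 | intermediate
16 | bis(trimethylsilyl) compound (C1=C2 enol silane, C7 silyl ether) | C[Si](C)(C)OC1=C[C@H]3[C@]4(C)CC[C@](O[Si](C)(C)C)(C(C)C)[C@@H]4[C@H](O3)C1 | intermediate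
17 | hydroxy enone (C1 ketone, C2=C3, C9 OH, C7 OH) | O=C1C=C[C@]2(C)CC[C@](O)(C(C)C)[C@@H]2[C@H](O)C1 | intermediate
18 | triol (C1 methyl carbinol of either configuration, C2=C3) | CC1(O)C=C[C@]2(C)CC[C@](O)(C(C)C)[C@@H]2[C@H](O)C1 | intermediate
19 | 4-hydroxybenzoic acid | OC(=O)c1ccc(O)cc1 | starting material
20 | triisopropylsilyl 4-(triisopropylsilyloxy)benzoate | CC(C)[Si](C(C)C)(C(C)C)OC(=O)c1ccc(O[Si](C(C)C)(C(C)C)C(C)C)cc1 | intermediate (not isolated)
21 | 4-(triisopropylsilyloxy)benzoic acid | CC(C)[Si](C(C)C)(C(C)C)Oc1ccc(cc1)C(O)=O | intermediate
22 | C9 4-(triisopropylsilyloxy)benzoate of 18 | CC1(O)C=C[C@]2(C)CC[C@](O)(C(C)C)[C@@H]2[C@H](OC(=O)c2ccc(O[Si](C(C)C)(C(C)C)C(C)C)cc2)C1 | intermediate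
23 | transposed enone (C3 ketone, C1(CH3)=C2) | CC1=CC(=O)[C@]2(C)CC[C@](O)(C(C)C)[C@@H]2[C@H](OC(=O)c2ccc(O[Si](C(C)C)(C(C)C)C(C)C)cc2)C1 | intermediate
24 | allylic alcohol (C3 OH cis to O9) | CC1=C[C@H](O)[C@]2(C)CC[C@](O)(C(C)C)[C@@H]2[C@H](OC(=O)c2ccc(O[Si](C(C)C)(C(C)C)C(C)C)cc2)C1 | intermediate
25 | isovaleryl chloride (3-methylbutanoyl chloride) | CC(C)CC(=O)Cl | starting material
26 | O-triisopropylsilyl ether of 27 | CC1=C[C@H](OC(=O)CC(C)C)[C@]2(C)CC[C@](O)(C(C)C)[C@@H]2[C@H](OC(=O)c2ccc(O[Si](C(C)C)(C(C)C)C(C)C)cc2)C1 | intermediate
27 | CNP0086724.3 (C3 isovalerate, C9 4-hydroxybenzoate of the cis-fused hydroazulene triol) | CC1=C[C@H](OC(=O)CC(C)C)[C@]2(C)CC[C@](O)(C(C)C)[C@@H]2[C@H](OC(=O)c2ccc(O)cc2)C1 | target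

## Step count and risks

Total: 18 steps. Longest linear sequence: 17 steps (steps 1–12 and 14–18); step 13 is a one-step side branch.

**Step 1 (key step).** The allyl cation may simply alkylate the furan at an α-carbon and lose a proton without closing the ring, and the acid-sensitive furan may polymerise during the heterogeneous silver-promoted ionisation. Fallback: generate a dibromo-oxyallyl zinc species from 1,1,3,3-tetrabromoacetone and Zn–Cu couple in the presence of 1, giving rac-2,4-dibromo-6-methyl-8-oxabicyclo[3.2.1]oct-6-en-3-one F1; reductive debromination (Zn–Cu couple, NH4Cl, MeOH) returns to the route at 4. The same two bonds and the same ring are formed.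

**Step 10.** Discrimination between the C2 and C10 protons may be eroded by mixed aggregates of the chiral amide with the C7 lithium alkoxide or by a substrate bias, giving incomplete regio- and enantio-selection. The enantiomeric purity of 17 can be no higher than the selectivity of the base, so it has to be checked at 17 and, if needed, raised by recrystallisation of ester 22. Fallback: open racemic 15 without selection (Me3SiOTf, Et3N, CH2Cl2; then citric acid, MeOH) and remove the half that opened toward C10 by chromatography, leaving racemic 17. Resolve it by lipase-catalysed acylation with vinyl acetate. The wanted enantiomer continues as 17 if it is the slow-reacting one; if it is the acylated one it is collected as the C9 acetate of 17 F2 and released by the same lipase in pH 7 buffer, returning to the route at 17.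

**Step 16.** If the cycloheptenone reacts through the other half-chair, hydride adds anti to the angular methyl and the facial selectivity at C3 is wrong. Fallback: take the C3 epimer of 24 F3 from 23 and invert it during acylation by Mitsunobu esterification with isovaleric acid (PPh3, DIAD, THF), arriving at 26.

**Step 8.** Capture of the planar C7 radical by O2 may be poorly face-selective, and simple reduction of the alkene by hydrogen-atom transfer may compete. Fallback: from 13, epoxidise with mCPBA (NaHCO3, CH2Cl2), where the bulkier reagent should keep to the outer face, giving the rac-C6–C7 epoxide F4; open it with LiBHEt3 at the secondary carbon C6 to return to the route at 14.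

**Step 3.** ZnCl2 or the acid chloride may cleave the dioxolane, and cycloaddition at the trisubstituted alkene may be slow. Fallback: run the cycloaddition on unprotected 4 (Zn–Cu couple, 6, POCl3) to the rac-dichlorocyclobutanone diketone F5; dechlorinate (Zn, NH4Cl, MeOH) to the rac-cyclobutanone diketone F6; homologate the far more reactive four-ring ketone (Me3SiCHN2, AlMe3, −78 °C) to the rac-C1,C7-diketone F7; then ketalise the unhindered C1 carbonyl selectively (ethylene glycol, PPTS), returning to the route at 11.

## Further compounds

F1 | step 1 | rac-2,4-dibromo-6-methyl-8-oxabicyclo[3.2.1]oct-6-en-3-one | O=C1C(Br)[C@H]2C(C)=C[C@H](O2)C1Br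
F2 | step 10 | C9 acetate of 17 | O=C1C=C[C@]2(C)CC[C@](O)(C(C)C)[C@@H]2[C@H](OC(C)=O)C1
F3 | step 16 | C3 epimer of 24 | CC1=C[C@@H](O)[C@]2(C)CC[C@](O)(C(C)C)[C@@H]2[C@H](OC(=O)c2ccc(O[Si](C(C)C)(C(C)C)C(C)C)cc2)C1
F4 | step 8 | rac-C6–C7 epoxide of 13 (oxygen on the face of H8) | C1COC2(O1)C[C@H]3[C@]4(C)C[C@H]5O[C@@]5(C(C)C)[C@@H]4[C@H](O3)C2
F5 | step 3 | rac-dichlorocyclobutanone diketone (C1 ketone free) | O=C1C[C@H]3[C@]4(C)C(Cl)(Cl)C(=O)[C@@H]4[C@H](O3)C1
F6 | step 3 | rac-cyclobutanone diketone | O=C1C[C@H]3[C@]4(C)CC(=O)[C@@H]4[C@H](O3)C1
F7 | step 3 | rac-C1,C7-diketone | O=C1C[C@H]3[C@]4(C)CCC(=O)[C@@H]4[C@H](O3)C1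
A1 | alternative 1 | trans-decalin C8 mesylate (C9 tertiary alcohol, C3 dioxolane, C7 triethylsilyl ether) | C1CC3(OCCO3)[C@]2(C)CC[C@](O[Si](CC)(CC)CC)(C(C)C)[C@H](OS(C)(=O)=O)[C@@]2(O)C1
A2 | alternative 1 | cis-fused hydroazulen-9-one (C3 dioxolane, C7 triethylsilyl ether) | C1CC3(OCCO3)[C@]2(C)CC[C@](O[Si](CC)(CC)CC)(C(C)C)[C@@H]2C(=O)C1
A3 | alternative 2 | methyl 2-diazobut-3-enoate | COC(=O)C(=[N+]=[N-])C=C
A4 | alternative 2 | cyclopentenyl 2-siloxydiene | C=C(O[Si](C)(C)C(C)(C)C)C1=C(C)CC[C@H]1C(C)C
A5 | alternative 2 | bicyclic cyclohepta-1,4-diene (C1 ester, C9 silyl enol ether) | COC(=O)C1=CC[C@]2(C)CC[C@@H](C(C)C)C2=C(O[Si](C)(C)C(C)(C)C)C1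
A6 | alternative 3 | cycloheptenyl carbinol dibenzyl ketal (C3 carbinol of either configuration, C9 triisopropylsilyl ether) | C1CC(O)(CCC(OCc2ccccc2)(OCc2ccccc2)C(C)C)C(C)=C[C@@H](O[Si](C(C)C)(C(C)C)C(C)C)C1
A7 | alternative 3 | cis-fused hydroazulen-3-one (C7 benzyl ether, C9 silyl ether epimeric to the target) | C1CC(=O)[C@]2(C)CC[C@](OCc3ccccc3)(C(C)C)[C@@H]2[C@@H](O[Si](C(C)C)(C(C)C)C(C)C)C1
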